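**Plan**

- Numbering (daucane): C1 quaternary ring-fusion carbon (CH3), C2 CH–OAc, C3 CH2, C4 C(OH)iPr, C5 ring-fusion CH, C6 CH–O-angelate, C7 CH2, C8/C9 oxirane (CH3 on C8), C10 CH–OAc next to C1.
- Retrosynthesis: esters and the C8–C9 oxirane come off, C10 and C2 go back to ketones, then the cyclopentane C1–C2–C3–C4–C5 is cut at C3–C4. Its oxygens on C2 and C4 flank the C3 methylene (a β-hydroxy ketone pattern), and the ring-fusion atoms C1 and C5 carry the two acyl arms trans.
- The 1,4-diketone is cut at C1–C2 and C5–C4: a cross-conjugated cycloheptadienone takes an alkenyl nucleophile at C5 and acetaldehyde at C1 in one flask. The dienone comes from cyclohepta-1,3-diene.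
- Forward: bought seven-membered ring, then oxygenated dimethyl dienone, then 1,4-diketone, then the cyclopentane closed last, then oxirane and esters.
- Stereochemistry: C6 by catalytic desymmetrisation of a meso endoperoxide; C5 anti to C6–O and C1 anti to C5; C4 in the ring closure; C2 (anti) and C10 (syn) by hydroxyl-directed reductions relayed from C4–OH; C8/C9 by epoxidation directed by C10–OH.

Key step: step 11

Remark: Why lines use the daucane numbers above; monocyclic compounds are named with their own ring locants. α/β refer to the usual drawing with the C1 methyl β; the target is 2α,10α-diacetoxy-6α-angeloyloxy-8α,9α-epoxydaucan-4β-ol, trans-fused (H5 α).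
Assumption: the oxirane is treated as a functional group put on the finished bicyclic carbon skeleton.
Assumption: cupreidine 9-O-acetate is taken as the pseudoenantiomer that leads to the (S)-enone in step 2; if the sense is the reverse, cupreine 9-O-acetate is used.

Step 1
Reactants: 1 cyclohepta-1,3-diene
Product: 2 6,7-dioxabicyclo[3.2.2]non-8-ene
Conditions: O2, visible light, tetraphenylporphyrin (cat.), CH2Cl2, 0 °C
Reagents that add atoms: dioxygen, O=O
Why: Singlet oxygen adds across the cyclic 1,3-diene in a [4+2] cycloaddition, and the meso endoperoxide carries oxygen at both diene termini without any stereocontrol being needed.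

Step 2
Reactants: 2 6,7-dioxabicyclo[3.2.2]non-8-ene
Product: 3 (S)-4-hydroxycyclohept-2-en-1-one
Conditions: cupreidine 9-O-acetate (10 mol %), CH2Cl2, rt
Reagents that add atoms: none
Why: Kornblum–DeLaMare rearrangement run as a desymmetrisation, in which the chiral base takes one of the two enantiotopic bridgehead protons, the O–O bond breaks and the surviving carbinol carbon (the later C6) is set, the source of all absolute configuration in the route.

Step 3
Reactants: 3 (S)-4-hydroxycyclohept-2-en-1-one
Product: 4 (S)-4-(tert-butyldimethylsilyloxy)cyclohept-2-en-1-one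
Conditions: TBSCl, imidazole, DMF, rt
Reagents that add atoms: tert-butyldimethylsilyl chloride, CC(C)(C)[Si](C)(C)Cl
Why: Standard silylation of the secondary allylic alcohol; the bulky silyl ether later shields one face in the conjugate addition and is kept until step 15.

Step 4
Reactants: 4 (S)-4-(tert-butyldimethylsilyloxy)cyclohept-2-en-1-one
Product: 5 (S)-4-(tert-butyldimethylsilyloxy)-2-iodocyclohept-2-en-1-one
Conditions: I2, pyridine, CH2Cl2, rt
Reagents that add atoms: iodine, II
Why: α-Iodination of the enone by the pyridine-mediated addition–iodination–elimination sequence (Baylis–Hillman type) touches only the enone α-carbon, the later C1.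

Step 5
Reactants: 5 (S)-4-(tert-butyldimethylsilyloxy)-2-iodocyclohept-2-en-1-one
Product: 6 (S)-4-(tert-butyldimethylsilyloxy)-2-methylcyclohept-2-en-1-one
Conditions: Me4Sn, PdCl2(PhCN)2 (5 mol %), AsPh3, CuI, NMP, 80 °C
Reagents that add atoms: tetramethylstannane, C[Sn](C)(C)C
Why: Stille coupling of the α-iodoenone under neutral conditions puts in the methyl group that ends as the angular CH3 on C1 without risk to the γ-silyloxy group.

Step 6
Reactants: 6 (S)-4-(tert-butyldimethylsilyloxy)-2-methylcyclohept-2-en-1-one
Product: 8 (S)-4-(tert-butyldimethylsilyloxy)-2-methylcyclohepta-2,6-dien-1-one, via trimethylsilyl dienol ether 7 (not isolated)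
Conditions: LDA, TMSCl, THF, −78 °C; then Pd(OAc)2 (10 mol %), O2 (1 atm), DMSO, rt
Reagents that add atoms: none
Why: Kinetic deprotonation can only occur at the α′-CH2 (C9) because the α-carbon is fully substituted, and Saegusa–Ito oxidation of the silyl dienol ether in its catalytic aerobic form should give the cross-conjugated dienone.

Step 7
Reactants: 8 (S)-4-(tert-butyldimethylsilyloxy)-2-methylcyclohepta-2,6-dien-1-one
Product: 10 (S)-4-(tert-butyldimethylsilyloxy)-2,6-dimethylcyclohepta-2,6-dien-1-one, via trimethylsilyl enol ether 9 (not isolated)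
Conditions: MeMgBr, CuBr·SMe2 (10 mol %), TMSCl, THF, −78 °C; then Pd(OAc)2 (10 mol %), O2 (1 atm), DMSO, rt
Reagents that add atoms: methylmagnesium bromide, C[Mg]Br
Why: Copper-catalysed conjugate addition of the methyl Grignard reagent should go to C8, the β-carbon of the enone arm that has neither an α-methyl nor a γ-silyloxy group, and a second Saegusa–Ito oxidation of the trapped silyl enol ether restores the C8=C9 double bond, so the transient stereocentre does not matter.

Step 8
Reactants: 10 (S)-4-(tert-butyldimethylsilyloxy)-2,6-dimethylcyclohepta-2,6-dien-1-one, 11 2-bromo-3-methylbut-1-ene, 12 acetaldehyde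
Product: 15 (5S,6S,7R)-5-(tert-butyldimethylsilyloxy)-7-(1-hydroxyethyl)-3,7-dimethyl-6-(3-methylbut-1-en-2-yl)cyclohept-2-en-1-one (both carbinol epimers), via alkenylmagnesium bromide 13 (not isolated), via bromomagnesium enolate 14 (not isolated)
Conditions: 11, Mg, THF, rt; CuBr·SMe2 (10 mol %), then 10, THF, −40 °C; then 12, −78 °C; aq. NH4Cl, −78 °C
Reagents that add atoms: none
Why: Copper-catalysed conjugate addition followed by aldol trapping of the magnesium enolate (three-component coupling): the alkenyl group should add to C5, the only β-carbon that is not fully substituted, anti to the vicinal 6-silyloxy group, and acetaldehyde then attacks the tetrasubstituted enolate at C1 anti to the new C5 substituent, which fixes the trans relation of the two future ring-fusion arms, while the uncontrolled carbinol centre is removed in step 9.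

Step 9
Reactants: 15 (5S,6S,7R)-5-(tert-butyldimethylsilyloxy)-7-(1-hydroxyethyl)-3,7-dimethyl-6-(3-methylbut-1-en-2-yl)cyclohept-2-en-1-one
Product: 16 (5S,6S,7R)-7-acetyl-5-(tert-butyldimethylsilyloxy)-3,7-dimethyl-6-(3-methylbut-1-en-2-yl)cyclohept-2-en-1-one
Conditions: Dess–Martin periodinane, CH2Cl2, rt
Reagents that add atoms: none
Why: Dess–Martin oxidation under neutral conditions gives the non-enolisable 1,3-diketone and removes the uncontrolled carbinol centre.

Step 10
Reactants: 16 (5S,6S,7R)-7-acetyl-5-(tert-butyldimethylsilyloxy)-3,7-dimethyl-6-(3-methylbut-1-en-2-yl)cyclohept-2-en-1-one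
Product: 17 (5S,6S,7R)-7-acetyl-5-(tert-butyldimethylsilyloxy)-3,7-dimethyl-6-(2-methylpropanoyl)cyclohept-2-en-1-one
Conditions: O3, CH2Cl2/MeOH, pyridine, −78 °C (to the end point of Sudan Red 7B); then Me2S
Reagents that add atoms: ozone, [O-][O+]=O
Why: Ozonolysis dosed to an indicator end point should select the electron-rich 1,1-disubstituted alkene over the electron-poor enone double bond and unveils the isobutyryl ketone (C4) that was carried as an alkene through the enolate chemistry.

Step 11
Reactants: 17 (5S,6S,7R)-7-acetyl-5-(tert-butyldimethylsilyloxy)-3,7-dimethyl-6-(2-methylpropanoyl)cyclohept-2-en-1-one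
Product: 19 6α-(tert-butyldimethylsilyloxy)-2α,4β-dihydroxydauc-8-en-10-one, via aldol 18 (not isolated)
Conditions: LDA (1.05 equiv.), THF, −78 to −40 °C; AcOH, −78 °C; then Me4NBH(OAc)3, MeCN/AcOH, −30 °C
Reagents that add atoms: none
Why: LDA removes a proton from the acetyl CH3 (C3), the least hindered acidic C–H, and the lithium enolate adds to the C4 ketone in an intramolecular aldol addition, the first stage of the classical 1,4-diketone cyclopentenone annulation, stopped here at the aldol by low temperature. The cyclopentane C1–C5 closes in the 5-(enolendo)-exo-trig mode, formally the less easy enolate closure but the one by which 1,4-diketones cyclise, and the trans ring fusion is already fixed by the trans acyl arms on C1 and C5. C4 is substrate-controlled: in the closing envelope the isopropyl group should turn to the face of H5, away from the vicinal C6 carbon and its silyloxy group, so the hydroxyl comes out β, cis to the C1 methyl. In the same flask the new tertiary hydroxyl binds the triacetoxyborohydride and delivers hydride to the β face of the C2 ketone (Evans–Saksena reduction), which should set C2–OH α, anti to C4–OH, and removes the aldol before it can revert or dehydrate. The step needs selectivity among three ketones and several acidic C–H bonds: the C10 enone has no α-proton on C1 and cannot be reached by the C3 enolate, the γ-protons on C7 and the hindered C5–H react more slowly with LDA than the CH3 group, and the weak hydride reduces only a ketone with a bound hydroxyl in 1,3-position, the conjugated C10 carbonyl being the slower one.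

Step 12
Reactants: 19 6α-(tert-butyldimethylsilyloxy)-2α,4β-dihydroxydauc-8-en-10-one
Product: 20 6α-(tert-butyldimethylsilyloxy)dauc-8-ene-2α,4β,10α-triol
Conditions: Et2BOMe, THF/MeOH, −78 °C; NaBH4; then evaporation from MeOH
Reagents that add atoms: none
Why: Narasaka–Prasad reduction, in which the diethylboryl group chelates the C2 oxygen and the C10 carbonyl on the α face and borohydride attacks the activated carbonyl from the open β face in a 1,2-sense, so the 1,3-syn diol (C10–OH α) should result.

Step 13
Reactants: 20 6α-(tert-butyldimethylsilyloxy)dauc-8-ene-2α,4β,10α-triol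
Product: 21 6α-(tert-butyldimethylsilyloxy)-8α,9α-epoxydaucane-2α,4β,10α-triol
Conditions: VO(acac)2 (5 mol %), t-BuOOH, CH2Cl2, 0 °C
Reagents that add atoms: tert-butyl hydroperoxide, CC(C)(C)OO
Why: Vanadium-catalysed epoxidation of the cyclic allylic alcohol delivers the peroxide oxygen from the metal alkoxide at C10 to the same (α) face of C8=C9, and the non-allylic hydroxyls have no alkene within reach.

Step 14
Reactants: 21 6α-(tert-butyldimethylsilyloxy)-8α,9α-epoxydaucane-2α,4β,10α-triol
Product: 22 2α,10α-diacetoxy-6α-(tert-butyldimethylsilyloxy)-8α,9α-epoxydaucan-4β-ol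
Conditions: Ac2O, pyridine, DMAP (cat.), CH2Cl2, rt
Reagents that add atoms: acetic anhydride, CC(=O)OC(C)=O
Why: DMAP-catalysed acylation esterifies the two secondary alcohols at C2 and C10, while the hindered tertiary C4 alcohol between the isopropyl group and C5 should stay free.

Step 15
Reactants: 22 2α,10α-diacetoxy-6α-(tert-butyldimethylsilyloxy)-8α,9α-epoxydaucan-4β-ol
Product: 23 2α,10α-diacetoxy-8α,9α-epoxydaucane-4β,6α-diol
Conditions: HF·pyridine, pyridine, THF, 0 °C to rt
Reagents that add atoms: none
Why: Buffered fluoride cleaves the silyl ether at C6 without the acyl migration or oxirane opening that basic or strongly acidic conditions would risk.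

Step 16
Reactants: 23 2α,10α-diacetoxy-8α,9α-epoxydaucane-4β,6α-diol, 24 angelic acid ((Z)-2-methylbut-2-enoic acid)
Product: 26 2α,10α-diacetoxy-6α-angeloyloxy-8α,9α-epoxydaucan-4β-ol (CNP0170993.1), via mixed anhydride 25 (not isolated)
Conditions: 24, 2,4,6-trichlorobenzoyl chloride, Et3N, toluene, rt, filtration; then 23, toluene, 80 °C
Reagents that add atoms: none
Why: Yamaguchi-type esterification through the mixed 2,4,6-trichlorobenzoic anhydride acylates the only free secondary alcohol (C6) and is run without DMAP, because nucleophilic catalysts isomerise the (Z)-2-methylbut-2-enoyl group to the (E) isomer.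

**Compound list**

1 | cyclohepta-1,3-diene | C1=CC=CCCC1 | starting material
2 | 6,7-dioxabicyclo[3.2.2]non-8-ene (meso endoperoxide) | O1O[C@H]2CCC[C@@H]1C=C2 | intermediate
3 | (S)-4-hydroxycyclohept-2-en-1-one | O[C@H]1CCCC(=O)C=C1 | intermediate
4 | (S)-4-(tert-butyldimethylsilyloxy)cyclohept-2-en-1-one | CC(C)(C)[Si](C)(C)O[C@H]1CCCC(=O)C=C1 | intermediate
5 | (S)-4-(tert-butyldimethylsilyloxy)-2-iodocyclohept-2-en-1-one | CC(C)(C)[Si](C)(C)O[C@H]1CCCC(=O)C(I)=C1 | intermediate
6 | (S)-4-(tert-butyldimethylsilyloxy)-2-methylcyclohept-2-en-1-one | CC(C)(C)[Si](C)(C)O[C@H]1CCCC(=O)C(C)=C1 | intermediate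
7 | trimethylsilyl dienol ether of 6 (new C=C from the carbonyl carbon to the α′-carbon) | CC(C)(C)[Si](C)(C)O[C@H]1CCC=C(O[Si](C)(C)C)C(C)=C1 | intermediate
8 | (S)-4-(tert-butyldimethylsilyloxy)-2-methylcyclohepta-2,6-dien-1-one | CC(C)(C)[Si](C)(C)O[C@H]1CC=CC(=O)C(C)=C1 | intermediate
9 | trimethylsilyl enol ether of the methyl conjugate adduct of 8 (epimers at the new methyl-bearing carbon) | CC(C)(C)[Si](C)(C)O[C@H]1CC(C)C=C(O[Si](C)(C)C)C(C)=C1 | intermediate
10 | (S)-4-(tert-butyldimethylsilyloxy)-2,6-dimethylcyclohepta-2,6-dien-1-one | CC(C)(C)[Si](C)(C)O[C@H]1CC(C)=CC(=O)C(C)=C1 | intermediate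
11 | 2-bromo-3-methylbut-1-ene | C=C(Br)C(C)C | starting material
12 | acetaldehyde | CC=O | starting material
13 | (3-methylbut-1-en-2-yl)magnesium bromide | C=C([Mg]Br)C(C)C | intermediate
14 | bromomagnesium enolate of the C5 adduct of 10 (alkenyl group trans to the silyloxy group) | CC(C)(C)[Si](C)(C)O[C@H]1CC(C)=CC(O[Mg]Br)=C(C)[C@@H]1C(=C)C(C)C | intermediate
15 | (5S,6S,7R)-5-(tert-butyldimethylsilyloxy)-7-(1-hydroxyethyl)-3,7-dimethyl-6-(3-methylbut-1-en-2-yl)cyclohept-2-en-1-one (both carbinol epimers) | CC(C)(C)[Si](C)(C)O[C@H]1CC(C)=CC(=O)[C@@](C)(C(C)O)[C@@H]1C(=C)C(C)C | intermediate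
16 | (5S,6S,7R)-7-acetyl-5-(tert-butyldimethylsilyloxy)-3,7-dimethyl-6-(3-methylbut-1-en-2-yl)cyclohept-2-en-1-one | CC(C)(C)[Si](C)(C)O[C@H]1CC(C)=CC(=O)[C@@](C)(C(C)=O)[C@@H]1C(=C)C(C)C | intermediate
17 | (5S,6S,7R)-7-acetyl-5-(tert-butyldimethylsilyloxy)-3,7-dimethyl-6-(2-methylpropanoyl)cyclohept-2-en-1-one | CC(C)(C)[Si](C)(C)O[C@H]1CC(C)=CC(=O)[C@@](C)(C(C)=O)[C@@H]1C(=O)C(C)C | intermediate
18 | 6α-(tert-butyldimethylsilyloxy)-4β-hydroxydauc-8-ene-2,10-dione (trans-fused) | CC(C)(C)[Si](C)(C)O[C@H]1CC(C)=CC(=O)[C@@]2(C)C(=O)C[C@@](O)(C(C)C)[C@H]12 | intermediate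
19 | 6α-(tert-butyldimethylsilyloxy)-2α,4β-dihydroxydauc-8-en-10-one | CC(C)(C)[Si](C)(C)O[C@H]1CC(C)=CC(=O)[C@@]2(C)[C@@H](O)C[C@@](O)(C(C)C)[C@H]12 | intermediate
20 | 6α-(tert-butyldimethylsilyloxy)dauc-8-ene-2α,4β,10α-triol | CC(C)(C)[Si](C)(C)O[C@H]1CC(C)=C[C@@H](O)[C@@]2(C)[C@@H](O)C[C@@](O)(C(C)C)[C@H]12 | intermediate
21 | 6α-(tert-butyldimethylsilyloxy)-8α,9α-epoxydaucane-2α,4β,10α-triol | CC(C)(C)[Si](C)(C)O[C@H]1C[C@@]2(C)O[C@H]2[C@@H](O)[C@@]2(C)[C@@H](O)C[C@@](O)(C(C)C)[C@H]12 | intermediate
22 | 2α,10α-diacetoxy-6α-(tert-butyldimethylsilyloxy)-8α,9α-epoxydaucan-4β-ol | CC(C)(C)[Si](C)(C)O[C@H]1C[C@@]2(C)O[C@H]2[C@@H](OC(C)=O)[C@@]2(C)[C@@H](OC(C)=O)C[C@@](O)(C(C)C)[C@H]12 | intermediate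
23 | 2α,10α-diacetoxy-8α,9α-epoxydaucane-4β,6α-diol | O[C@H]1C[C@@]2(C)O[C@H]2[C@@H](OC(C)=O)[C@@]2(C)[C@@H](OC(C)=O)C[C@@](O)(C(C)C)[C@H]12 | intermediate
24 | angelic acid, (Z)-2-methylbut-2-enoic acid | C/C=C(/C)C(=O)O | starting material
25 | (Z)-2-methylbut-2-enoic 2,4,6-trichlorobenzoic anhydride | C/C=C(/C)C(=O)OC(=O)c1c(Cl)cc(Cl)cc1Cl | intermediate
26 | 2α,10α-diacetoxy-6α-angeloyloxy-8α,9α-epoxydaucan-4β-ol (CNP0170993.1) | C/C=C(/C)C(=O)O[C@H]1C[C@@]2(C)O[C@H]2[C@@H](OC(C)=O)[C@@]2(C)[C@@H](OC(C)=O)C[C@@](O)(C(C)C)[C@H]12 | target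

**Totals**

Total step count: 16. Longest linear sequence: 16 steps (1 to 26).

**Steps most likely to fail**

Step 11 (key step). The closure is of the 5-(enolendo) kind onto a hindered ketone and may be slow. Proton transfer to C7 or C5 could then lead to loss of the silyloxy group by β-elimination, the aldol could revert or dehydrate, and excess hydride could go on to the C10 carbonyl under direction of the new C2 hydroxyl. Fallback: setting out from 17, the kinetic enolate is trapped as it forms (LDA added to 17 in the presence of TMSCl, THF, −78 °C) to give the trimethylsilyl enol ether of the acetyl group F1. TiCl4 in CH2Cl2 at −78 °C then activates the C4 ketone for an intramolecular Mukaiyama aldol addition of the neutral enol ether, which needs no base and ends in a chelated titanium aldolate that should not revert. Aldol 18 is isolated and reduced with Me4NBH(OAc)3 in a separate, monitored operation, which comes back to the route at 19.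

Step 8. The branched alkenyl copper species may add too slowly to the α-methyl, γ-silyloxy enone arm. Deprotonation at C7 with loss of the silyloxy group (aromatisation to a tropone) or 1,2-addition would then compete, and the enolate might be protonated before it is trapped. Fallback: setting out from 10 (with 13 made from 11 as before), the addition is run with TMSCl and DMPU (CuBr·SMe2, THF, −78 °C), which accelerates conjugate addition and delivers the isolable trimethylsilyl enol ether F2. A Mukaiyama aldol addition of F2 to 12 (TiCl4, CH2Cl2, −78 °C) then forms the quaternary centre anti to the C5 substituent and comes back to the route at 15.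

Step 12. Facial selectivity may be poor, because the chelate has to send the hydride to the face that also carries the C1 methyl group, or conjugate reduction may intervene. Fallback: reagent control in place of substrate control. Corey–Bakshi–Shibata reduction of 19 with (S)-2-methyl-CBS-oxazaborolidine and catecholborane in toluene at −78 °C treats the quaternary C1 as the large and the vinylic C9 as the small substituent, for which the model predicts hydride delivery to the β face. It sets out from 19 and comes back at 20; no new compound is made (F0).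

**Further compounds**

F1 | step 11 | trimethylsilyl enol ether of the acetyl group of 17 | CC(C)(C)[Si](C)(C)O[C@H]1CC(C)=CC(=O)[C@@](C)(C(=C)O[Si](C)(C)C)[C@@H]1C(=O)C(C)C
F2 | step 8 | trimethylsilyl enol ether of the C5 alkenyl adduct of 10 | CC(C)(C)[Si](C)(C)O[C@H]1CC(C)=CC(O[Si](C)(C)C)=C(C)[C@@H]1C(=C)C(C)C
F0 | step 12 | none | none
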